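**Abbreviation:** TBS = tert-butyldimethylsilyl. Compound numbers are those of the steps and of the compound list.

## Analysis of the target

Target 26 is a linear array of five rings. Ring A is a benzene carrying the (E)-3-hydroxyprop-1-enyl chain and is fused to a 2,3-dihydro-1,4-dioxine (ring B). The benzylic carbon of ring B carries a second benzene (ring C), fused to a second dioxine (ring D), which in turn carries the 3,4-dihydroxyphenyl group (ring E).

Each dioxine has two adjacent stereocentres, an O–CH(aryl) carbon and an O–CH(CH2OH) carbon. All four are R, so both rings are trans-disubstituted. The two pairs are separated by ring C, so neither can direct the other.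

The two dioxines differ in regiochemistry. In ring D the aryl-bearing carbon sits on the ring C oxygen para to the ring B attachment. In ring B the aryl-bearing carbon sits on the ring A oxygen meta to the propenol chain.

Sensitive groups are the free catechol of ring E (oxidation, especially under base), the allylic alcohol (acid, hydrogenation) and the two benzylic aryl ether carbons, each para to an oxygen and therefore prone to ionisation and epimerisation under acid.

The difficulty is threefold: two remote trans pairs must be set under reagent control, the two oxygens of each catechol must be told apart without long protection sequences, and the protecting groups must leave under conditions that the alkene and the benzylic ethers survive.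

The strategy rests on ring D. Its O–CH(CH2OH)–CH(aryl)–O unit, read from the ring C oxygen meta to the C1 substituent to the oxygen para to it, is the one-carbon homologue of the O–CH(aryl)–O unit of a 2-aryl-1,3-benzodioxole, that is, of the plain acetal between a ring C catechol and the ring E aldehyde.

## Retrosynthetic reasoning

**26 ⇐ 25 ⇐ 24.** All four hydroxyl groups are carried as TBS ethers, so one desilylation ends the synthesis without acid or hydrogen. The allylic alcohol is traced to the methyl enoate of 24 by 1,2-hydride reduction. Carrying the chain as an enoate from the start of the ring A fragment removes a separate chain-extension sequence at the end.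

**24 ⇐ 23.** Ring B is cut at the bond between the ring A carbon meta to the chain and the benzylic oxygen. Cutting at the aryl carbon, and not at the benzylic carbon, means the ionisable benzylic stereocentre is never an electrophile. The forward reaction is a palladium-catalysed intramolecular etherification of the aryl bromide in 23, which leaves the carbinol C–O bond intact and so proceeds with retention.

**23 ⇐ 22 ⇐ 21 ⇐ 19 + 11.** The C–C bond between the carbinol carbon and the aryloxy-bearing carbon is cut, which leads to aldehyde 11 and the aryloxyacetyl imide 19. The forward syn-aldol reaction sets both ring B stereocentres under control of the auxiliary in 19. The ring A oxygen para to the chain is already on the nucleophile, so the regiochemistry of ring B is fixed by construction. A syn adduct closed with retention is the trans dioxine. Reductive removal of the auxiliary (21 to 22) and silylation of the primary hydroxyl (22 to 23) prepare the closure. Because the auxiliary is enantiopure, any minor enantiomer of 11 becomes a diastereomer at 21 and can be removed.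

**19 ⇐ 17 ⇐ 16 ⇐ 14 ⇐ 12 + 13 + 15.** The imide comes from acid 17, the acid from tert-butyl ester 16, and 16 from a Wittig reaction of aldehyde 14 with ylide 15. Aldehyde 14 is the O-alkylation product of phenol 12 with bromoacetate 13. The bromine of 12 is the later etherification handle and its formyl group becomes the chain.

**11 ⇐ 10 ⇐ 9 ⇐ 8.** The formyl group of 11 and its silyloxymethyl group both derive from the two esters of 8. Full reduction gives diol 9, and only the benzylic alcohol of 9 is oxidised, which differentiates the two positions without protecting groups.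

**8 ⇐ 5 + 6.** This is the key disconnection. The O–CH(CO2Et) bond and the CH(CO2Et)–CH(aryl) bond of ring D are cut together, which removes one carbon from the ring and leaves the benzodioxole 5 and ethyl diazoacetate 6. The forward reaction must insert the carbene carbon into the acetal C–O bond on the side of the oxygen meta to the ester, make the trans isomer, and do so enantioselectively. The acetal stereocentre of 5 is lost on the way, so 5 can be racemic.

**5 ⇐ 3 + 4; 3 ⇐ 2 ⇐ 1.** The acetal is cut at both C–O bonds to the catechol ester 4 and the dimethyl acetal 3 of the silylated aldehyde 2, which comes from 1. No differentiation of the catechol oxygens of 4 is needed at this stage; the ester does it electronically in the key step.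

## Alternatives that were turned down

**Alternative 1:** Ring B is cut at the bond between the ring A oxygen para to the formyl group and the hydroxymethyl-bearing carbon. This leads from the bis-benzodioxane aldehyde A1 back to the aryloxy(aryl)methyl oxirane A2.
- Forward step: the phenoxide of A2, formed with K2CO3, opens the terminal epoxide at its inner carbon in a 6-exo-tet closure with inversion and releases the primary hydroxyl.
- For it: the closure is favoured over the 7-endo mode and is stereospecific, the phenol para to a formyl group is acidic enough for a mild base, and every reaction type is well known. Each single step is more predictable than the carbene step chosen here.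
- Against it: A2 must already contain ring D complete plus two more stereocentres. One is a benzylic aryl ether on a para-oxygenated ring, which must be installed by substitution at an ionisation-prone benzylic carbon, most plausibly from an electron-rich aryl glycidol, a labile class. The two ring A oxygens must be told apart by protection. The benzyl ethers of A1 must later be removed next to benzylic dioxine C–O bonds and, if left to the end, the alkene. The disconnection offers nothing for ring D, which would need a comparable multi-step treatment, so the sequence is long and linear.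
- Comparison: the chosen strategy gives up predictability in one step, but forms ring D with two bonds and both stereocentres from an acetal that needs no differentiation of the catechol oxygens, and it builds ring B without making its benzylic carbon an electrophile.

**Alternative 2:** The benzylic O–CH(aryl) bond of ring B is cut and the benzylic carbon is returned to a CH2 group. This leads from the ring A–B benzodioxane A3 to the 2-aryloxy-3-arylpropyl ether A4, whose single stereocentre would come from a chiral-pool epoxide.
- Forward step: DDQ abstracts hydride from the benzylic CH2 of A4 and the ortho phenol of ring A traps the para-alkoxybenzyl cation; the existing centre steers the new one to the trans arrangement.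
- For it: no pre-oxidised benzylic carbon, no chiral catalyst and one purchased stereocentre per ring. On the cost of stereocontrol it is stronger than the chosen route.
- Against it: the aryl ring of A4 has one alkoxy donor and a bromine, so hydride abstraction is slow and must compete with oxidation of the two O-benzyl CH2 groups and of the free phenol. The trans preference of a cation closure is a bias, not a guarantee. A3 is only the ring A–B half: the bromine must become the ring C oxygen, the ring C catechol must be unmasked, and ring D must then be built with the opposite regiochemistry on a more electron-rich substrate that carries the oxidisable benzylic C–H of the first dioxine.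
- Comparison: step count and late-stage oxidant compatibility are worse. The chosen strategy makes ring D first and in one step, when nothing valuable is at risk, and assembles from ring E towards ring A so that the sensitive chain arrives last.

**Alternative 3:** Only the O–CH(aryl) bond of ring D is cut, returning the trans diester A5 to the (Z)-α-aryloxy cinnamate A6 with a free phenol para to the ring C ester.
- Forward step: a bifunctional cinchona squaramide deprotonates the phenol and directs its 6-endo-trig oxa-Michael addition to the β-carbon; protonation of the enolate gives the trans ester.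
- For it: it aims at the same kind of intermediate as 8, is metal-free, and belongs to a reaction class with established models for enantio-induction, which the carbene step lacks. On that point it is the stronger proposal.
- Against it: A6 is a poor acceptor, because the α-aryloxy group and the 3,4-dialkoxyphenyl group both push electron density into the alkene. The nucleophile is a phenoxide conjugated to an ester, a weak nucleophile and a good leaving group, so the addition is reversible by E1cB ring opening and the enantiomeric purity would erode under the base that induces it. A6 also needs a mono-functionalised catechol and a Z-selective olefination, several steps for one bond, and its benzyl ethers bring the deprotection conflict noted above.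
- Comparison: the chosen ring expansion forms two bonds instead of one, takes its regiochemistry from the electronic difference of the two acetal oxygens without protection, runs without base so the retro-oxa-Michael channel stays closed, and needs three steps to its precursor.

Key step: step 4

**Assumption:** the (S,S) enantiomer of the bis(oxazoline) is written for step 4. The sense of induction cannot be derived with confidence; if the (2S,3R) enantiomer of 8 should form, the mirror-image ligand is used and nothing else changes.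

## Route

Step 1
Reactants: 1 3,4-dihydroxybenzaldehyde
Product: 2 3,4-bis(tert-butyldimethylsilyloxy)benzaldehyde
Conditions: TBSCl, imidazole, DMF, 0 °C to rt
Reagents that add atoms: tert-butyldimethylsilyl chloride, CC(C)(C)[Si](C)(C)Cl
Why: Standard silylation of both phenols; the silyl ethers are inert to a copper carbene and make ring E a strong cation-stabilising group for step 4.

Step 2
Reactants: 2 3,4-bis(tert-butyldimethylsilyloxy)benzaldehyde
Product: 3 4-(dimethoxymethyl)-1,2-bis(tert-butyldimethylsilyloxy)benzene
Conditions: HC(OMe)3, PPTS (cat.), MeOH, rt; then Et3N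
Reagents that add atoms: trimethyl orthoformate, COC(OC)OC
Why: Acid-catalysed acetalisation driven by the orthoformate as water scavenger; aryl silyl ethers tolerate the weak acid.

Step 3
Reactants: 3 4-(dimethoxymethyl)-1,2-bis(tert-butyldimethylsilyloxy)benzene; 4 methyl 3,4-dihydroxybenzoate
Product: 5 racemic methyl 2-[3,4-bis(tert-butyldimethylsilyloxy)phenyl]-1,3-benzodioxole-5-carboxylate
Conditions: CSA (cat.), toluene, 80 °C, 4 Å molecular sieves (removal of MeOH); then Et3N
Reagents that add atoms: none
Why: Transacetalisation through the ring E stabilised oxocarbenium ion, pulled to the cyclic aryl acetal by removal of methanol. The product is racemic, which does not matter because this centre is erased in step 4.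

Step 4
Reactants: 5 racemic methyl 2-[3,4-bis(tert-butyldimethylsilyloxy)phenyl]-1,3-benzodioxole-5-carboxylate; 6 ethyl diazoacetate
Product: 8 3-ethyl 6-methyl (2R,3S)-2-[3,4-bis(tert-butyldimethylsilyloxy)phenyl]-2,3-dihydro-1,4-benzodioxine-3,6-dicarboxylate (trans), via oxonium ylide 7 (not isolated)
Conditions: Cu(MeCN)4PF6 (5 mol%), (S,S)-t-Bu-box [2,2'-(propane-2,2-diyl)bis((4S)-4-tert-butyl-4,5-dihydrooxazole)] (6 mol%), CH2Cl2, rt, slow addition of 6
Reagents that add atoms: none
Why: Proposed new method: Cu(MeCN)4PF6 (monovalent copper) with the bis(oxazoline) decomposes 6 to an electrophilic copper carbene, which is attacked by O3 of 5, the acetal oxygen meta to the ester and not conjugated with it, to give the copper-associated oxonium ylide 7. Heterolysis of the C2–O3 bond of 7 should be easy because the cation is stabilised by O1 and by the para silyloxy group of ring E, and it leaves an oxocarbenium ion held next to a copper-bound ester enolate. Recombination at carbon forms the C–C bond and closes ring D by a 6-endo-trig attack on the oxocarbenium carbon (6-enolexo for the enolate), overall a [1,2]-Stevens shift that expands the five-membered acetal to the six-membered ring. The closest known reaction types are metal-carbene oxonium ylide ring expansions of 2-aryl-1,3-dioxolanes to 1,4-dioxanes and the enantioselective copper-catalysed expansion of oxetanes to tetrahydrofurans with diazoesters; aryl acetal oxygens as ylide donors are not covered by them. The trans relationship of C2 and C3 should follow from a chair-like recombination with the aryl and ester groups pseudo-equatorial. The absolute configuration of both centres has to come from the ligand on the copper-bound enolate, which selects one face of the planar oxocarbenium ion; as the acetal centre of 5 is lost in that ion, both enantiomers of 5 converge. The step needs selection between the two acetal oxygens (secured by the ester, which deactivates the para oxygen O1), C- over O-recombination, and suppression of carbene dimerisation and of insertion into the acetal C–H bond (slow addition of 6).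

Step 5
Reactants: 8 3-ethyl 6-methyl (2R,3S)-2-[3,4-bis(tert-butyldimethylsilyloxy)phenyl]-2,3-dihydro-1,4-benzodioxine-3,6-dicarboxylate
Product: 9 [(2R,3R)-2-[3,4-bis(tert-butyldimethylsilyloxy)phenyl]-2,3-dihydro-1,4-benzodioxine-3,6-diyl]dimethanol
Conditions: DIBAL-H, CH2Cl2, −78 to 0 °C; aq. KNaC4H4O6
Reagents that add atoms: none
Why: Hydride reduction of both esters under non-basic conditions, which avoids enolisation and E1cB opening of ring D. C3 keeps its geometry and only its descriptor changes from S to R.

Step 6
Reactants: 9 [(2R,3R)-2-[3,4-bis(tert-butyldimethylsilyloxy)phenyl]-2,3-dihydro-1,4-benzodioxine-3,6-diyl]dimethanol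
Product: 10 (2R,3R)-2-[3,4-bis(tert-butyldimethylsilyloxy)phenyl]-3-(hydroxymethyl)-2,3-dihydro-1,4-benzodioxine-6-carbaldehyde
Conditions: MnO2, CH2Cl2, rt
Reagents that add atoms: none
Why: MnO2 oxidises benzylic alcohols and leaves the aliphatic primary alcohol, so the two former ester positions are differentiated without protection.

Step 7
Reactants: 10 (2R,3R)-2-[3,4-bis(tert-butyldimethylsilyloxy)phenyl]-3-(hydroxymethyl)-2,3-dihydro-1,4-benzodioxine-6-carbaldehyde
Product: 11 (2R,3R)-2-[3,4-bis(tert-butyldimethylsilyloxy)phenyl]-3-[(tert-butyldimethylsilyloxy)methyl]-2,3-dihydro-1,4-benzodioxine-6-carbaldehyde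
Conditions: TBSCl, imidazole, CH2Cl2, 0 °C to rt
Reagents that add atoms: tert-butyldimethylsilyl chloride, CC(C)(C)[Si](C)(C)Cl
Why: Silylation of the primary alcohol so that it does not consume the boron reagent of step 12; a third TBS group keeps the final deprotection uniform.

Step 8
Reactants: 12 3-bromo-4-hydroxybenzaldehyde; 13 tert-butyl bromoacetate
Product: 14 tert-butyl 2-(2-bromo-4-formylphenoxy)acetate
Conditions: K2CO3, DMF, rt
Reagents that add atoms: none
Why: Williamson ether synthesis; the acidic phenol para to the formyl group is alkylated cleanly by the α-bromo ester.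

Step 9
Reactants: 14 tert-butyl 2-(2-bromo-4-formylphenoxy)acetate; 15 methyl (triphenylphosphoranylidene)acetate
Product: 16 methyl (E)-3-[3-bromo-4-(2-tert-butoxy-2-oxoethoxy)phenyl]prop-2-enoate
Conditions: toluene, 80 °C
Reagents that add atoms: none
Why: Wittig reaction of a stabilised ylide, which should give the (E)-enoate; this installs the three-carbon chain of ring A at the ester oxidation level.

Step 10
Reactants: 16 methyl (E)-3-[3-bromo-4-(2-tert-butoxy-2-oxoethoxy)phenyl]prop-2-enoate
Product: 17 2-[2-bromo-4-[(E)-3-methoxy-3-oxoprop-1-enyl]phenoxy]acetic acid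
Conditions: TFA, CH2Cl2, rt
Reagents that add atoms: none
Why: Acidolysis of the tert-butyl ester through the tert-butyl cation; the methyl enoate is untouched.

Step 11
Reactants: 17 2-[2-bromo-4-[(E)-3-methoxy-3-oxoprop-1-enyl]phenoxy]acetic acid
Product: 19 methyl (E)-3-[4-[2-[(4S)-4-benzyl-2-oxooxazolidin-3-yl]-2-oxoethoxy]-3-bromophenyl]prop-2-enoate, via mixed pivalic anhydride 18 (not isolated)
Conditions: t-BuCOCl, Et3N, THF, −20 °C; then (S)-4-benzyloxazolidin-2-one, LiCl, −20 °C to rt
Reagents that add atoms: (S)-4-benzyloxazolidin-2-one, O=C1OC[C@H](Cc2ccccc2)N1; pivaloyl chloride, CC(C)(C)C(Cl)=O (its atoms remain only in 18)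
Why: N-Acylation of the auxiliary through the mixed anhydride, which is attacked at its less hindered carbonyl; no strong base is used, so the enoate is safe.

Step 12
Reactants: 19 methyl (E)-3-[4-[2-[(4S)-4-benzyl-2-oxooxazolidin-3-yl]-2-oxoethoxy]-3-bromophenyl]prop-2-enoate; 11 (2R,3R)-2-[3,4-bis(tert-butyldimethylsilyloxy)phenyl]-3-[(tert-butyldimethylsilyloxy)methyl]-2,3-dihydro-1,4-benzodioxine-6-carbaldehyde
Product: 21 (4S)-4-benzyl-3-[(2S,3R)-2-[2-bromo-4-[(E)-3-methoxy-3-oxoprop-1-enyl]phenoxy]-3-hydroxy-3-[(2R,3R)-2-[3,4-bis(tert-butyldimethylsilyloxy)phenyl]-3-[(tert-butyldimethylsilyloxy)methyl]-2,3-dihydro-1,4-benzodioxin-6-yl]propanoyl]oxazolidin-2-one, via dibutylboron Z-enolate 20 (not isolated)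
Conditions: 19, Bu2BOTf, i-Pr2NEt, CH2Cl2, −78 to 0 °C; then 11, −78 to 0 °C; pH 7 buffer (KH2PO4/K2HPO4), MeOH, H2O2, 0 °C
Reagents that add atoms: dibutylboron triflate, CCCCB(CCCC)OS(=O)(=O)C(F)(F)F (its atoms remain only in 20)
Why: Evans syn-aldol reaction: the Z-boron enolate 20 adds to 11 through a chair-like Zimmerman–Traxler transition state on the face away from the benzyl group of the auxiliary, which should set C2 as S and the carbinol carbon C3 as R. The ring A oxygen para to the enoate is thereby fixed on C2, so the regiochemistry of ring B is decided here. The stereocentres of 11 are remote, and an adduct from any minor enantiomer of 11 is a separable diastereomer.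

Step 13
Reactants: 21 the syn-aldol adduct of step 12
Product: 22 methyl (E)-3-[3-bromo-4-[(1R,2R)-1,3-dihydroxy-1-[(2R,3R)-2-[3,4-bis(tert-butyldimethylsilyloxy)phenyl]-3-[(tert-butyldimethylsilyloxy)methyl]-2,3-dihydro-1,4-benzodioxin-6-yl]propan-2-yl]oxyphenyl]prop-2-enoate
Conditions: NaBH4, THF/H2O, 0 °C to rt
Reagents that add atoms: none
Why: Reductive cleavage of the N-acyl oxazolidinone; the imide carbonyl is far more electrophilic than the conjugated methyl ester. The aryloxy carbon keeps its geometry and its descriptor changes from S to R.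

Step 14
Reactants: 22 the 1,3-diol of step 13
Product: 23 methyl (E)-3-[3-bromo-4-[(1R,2R)-3-(tert-butyldimethylsilyloxy)-1-hydroxy-1-[(2R,3R)-2-[3,4-bis(tert-butyldimethylsilyloxy)phenyl]-3-[(tert-butyldimethylsilyloxy)methyl]-2,3-dihydro-1,4-benzodioxin-6-yl]propan-2-yl]oxyphenyl]prop-2-enoate
Conditions: TBSCl, imidazole, CH2Cl2, 0 °C
Reagents that add atoms: tert-butyldimethylsilyl chloride, CC(C)(C)[Si](C)(C)Cl
Why: Selective silylation of the primary over the hindered secondary benzylic hydroxyl. It is needed because the primary hydroxyl could otherwise close an isomeric six-membered ring in step 15.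

Step 15
Reactants: 23 the bromo alcohol of step 14
Product: 24 methyl (E)-3-[(2R,3R)-3-[(2R,3R)-2-[3,4-bis(tert-butyldimethylsilyloxy)phenyl]-3-[(tert-butyldimethylsilyloxy)methyl]-2,3-dihydro-1,4-benzodioxin-6-yl]-2-[(tert-butyldimethylsilyloxy)methyl]-2,3-dihydro-1,4-benzodioxin-6-yl]prop-2-enoate
Conditions: Pd(OAc)2 (5 mol%), 2-(di-tert-butylphosphino)-1,1'-binaphthyl (6 mol%), K3PO4, toluene, 70 °C
Reagents that add atoms: none
Why: Intramolecular Buchwald–Hartwig etherification: oxidative addition of zerovalent palladium into the C–Br bond, alkoxide coordination and C–O reductive elimination close ring B. The carbinol C–O bond is not broken, so the benzylic centre is retained and the syn adduct should give the trans ring; the bulky electron-rich phosphine favours reductive elimination over β-hydride elimination.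

Step 16
Reactants: 24 the bis-benzodioxane methyl enoate of step 15
Product: 25 (E)-3-[(2R,3R)-3-[(2R,3R)-2-[3,4-bis(tert-butyldimethylsilyloxy)phenyl]-3-[(tert-butyldimethylsilyloxy)methyl]-2,3-dihydro-1,4-benzodioxin-6-yl]-2-[(tert-butyldimethylsilyloxy)methyl]-2,3-dihydro-1,4-benzodioxin-6-yl]prop-2-en-1-ol
Conditions: DIBAL-H, CH2Cl2, −78 °C; aq. KNaC4H4O6
Reagents that add atoms: none
Why: 1,2-Reduction of the enoate to the (E)-allylic alcohol; no other reducible group is present and the silyl ethers are stable.

Step 17
Reactants: 25 the tetrakis-silyl allylic alcohol of step 16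
Product: 26 (E)-3-[(2R,3R)-3-[(2R,3R)-2-(3,4-dihydroxyphenyl)-3-(hydroxymethyl)-2,3-dihydro-1,4-benzodioxin-6-yl]-2-(hydroxymethyl)-2,3-dihydro-1,4-benzodioxin-6-yl]prop-2-en-1-ol (target)
Conditions: Bu4NF, AcOH, THF, 0 °C to rt, argon
Reagents that add atoms: none
Why: Fluoride cleavage of the two aryl and two alkyl silyl ethers; acetic acid buffers the phenoxides so that the catechol is not oxidised, and the medium stays too weakly acidic to ionise the allylic alcohol or the benzylic ethers.

## Compound list

1 | 3,4-dihydroxybenzaldehyde | O=Cc1ccc(O)c(O)c1 | starting material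
2 | 3,4-bis(tert-butyldimethylsilyloxy)benzaldehyde | O=Cc1ccc(O[Si](C)(C)C(C)(C)C)c(O[Si](C)(C)C(C)(C)C)c1 | intermediate
3 | 4-(dimethoxymethyl)-1,2-bis(tert-butyldimethylsilyloxy)benzene | COC(OC)c1ccc(O[Si](C)(C)C(C)(C)C)c(O[Si](C)(C)C(C)(C)C)c1 | intermediate
4 | methyl 3,4-dihydroxybenzoate | COC(=O)c1ccc(O)c(O)c1 | starting material
5 | racemic methyl 2-[3,4-bis(tert-butyldimethylsilyloxy)phenyl]-1,3-benzodioxole-5-carboxylate | COC(=O)c1ccc2c(c1)OC(c1ccc(O[Si](C)(C)C(C)(C)C)c(O[Si](C)(C)C(C)(C)C)c1)O2 | intermediate
6 | ethyl diazoacetate | CCOC(=O)C=[N+]=[N-] | starting material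
7 | oxonium ylide at O3 of 5 (copper-associated; drawn as the free ylide) | COC(=O)c1ccc2c(c1)[O+]([CH-]C(=O)OCC)C(c1ccc(O[Si](C)(C)C(C)(C)C)c(O[Si](C)(C)C(C)(C)C)c1)O2 | intermediate (not isolated)
8 | 3-ethyl 6-methyl (2R,3S)-2-[3,4-bis(tert-butyldimethylsilyloxy)phenyl]-2,3-dihydro-1,4-benzodioxine-3,6-dicarboxylate | COC(=O)c1ccc2c(c1)O[C@H](C(=O)OCC)[C@@H](c1ccc(O[Si](C)(C)C(C)(C)C)c(O[Si](C)(C)C(C)(C)C)c1)O2 | intermediate
9 | [(2R,3R)-2-[3,4-bis(tert-butyldimethylsilyloxy)phenyl]-2,3-dihydro-1,4-benzodioxine-3,6-diyl]dimethanol | OCc1ccc2c(c1)O[C@H](CO)[C@@H](c1ccc(O[Si](C)(C)C(C)(C)C)c(O[Si](C)(C)C(C)(C)C)c1)O2 | intermediate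
10 | (2R,3R)-2-[3,4-bis(tert-butyldimethylsilyloxy)phenyl]-3-(hydroxymethyl)-2,3-dihydro-1,4-benzodioxine-6-carbaldehyde | O=Cc1ccc2c(c1)O[C@H](CO)[C@@H](c1ccc(O[Si](C)(C)C(C)(C)C)c(O[Si](C)(C)C(C)(C)C)c1)O2 | intermediate
11 | (2R,3R)-2-[3,4-bis(tert-butyldimethylsilyloxy)phenyl]-3-[(tert-butyldimethylsilyloxy)methyl]-2,3-dihydro-1,4-benzodioxine-6-carbaldehyde | O=Cc1ccc2c(c1)O[C@H](CO[Si](C)(C)C(C)(C)C)[C@@H](c1ccc(O[Si](C)(C)C(C)(C)C)c(O[Si](C)(C)C(C)(C)C)c1)O2 | intermediate
12 | 3-bromo-4-hydroxybenzaldehyde | O=Cc1ccc(O)c(Br)c1 | starting material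
13 | tert-butyl bromoacetate | CC(C)(C)OC(=O)CBr | starting material
14 | tert-butyl 2-(2-bromo-4-formylphenoxy)acetate | CC(C)(C)OC(=O)COc1ccc(C=O)cc1Br | intermediate
15 | methyl (triphenylphosphoranylidene)acetate | COC(=O)C=P(c1ccccc1)(c1ccccc1)c1ccccc1 | starting material
16 | methyl (E)-3-[3-bromo-4-(2-tert-butoxy-2-oxoethoxy)phenyl]prop-2-enoate | COC(=O)/C=C/c1ccc(OCC(=O)OC(C)(C)C)c(Br)c1 | intermediate
17 | 2-[2-bromo-4-[(E)-3-methoxy-3-oxoprop-1-enyl]phenoxy]acetic acid | COC(=O)/C=C/c1ccc(OCC(=O)O)c(Br)c1 | intermediate
18 | mixed anhydride of 17 with pivalic acid | COC(=O)/C=C/c1ccc(OCC(=O)OC(=O)C(C)(C)C)c(Br)c1 | intermediate (not isolated)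
19 | methyl (E)-3-[4-[2-[(4S)-4-benzyl-2-oxooxazolidin-3-yl]-2-oxoethoxy]-3-bromophenyl]prop-2-enoate | COC(=O)/C=C/c1ccc(OCC(=O)N2C(=O)OC[C@@H]2Cc2ccccc2)c(Br)c1 | intermediate
20 | (Z)-dibutylboron enolate of 19 | CCCCB(CCCC)O/C(=C\Oc1ccc(/C=C/C(=O)OC)cc1Br)N1C(=O)OC[C@@H]1Cc1ccccc1 | intermediate (not isolated)
21 | (4S)-4-benzyl-3-[(2S,3R)-2-[2-bromo-4-[(E)-3-methoxy-3-oxoprop-1-enyl]phenoxy]-3-hydroxy-3-[(2R,3R)-2-[3,4-bis(tert-butyldimethylsilyloxy)phenyl]-3-[(tert-butyldimethylsilyloxy)methyl]-2,3-dihydro-1,4-benzodioxin-6-yl]propanoyl]oxazolidin-2-one | O[C@H](c1ccc2c(c1)O[C@H](CO[Si](C)(C)C(C)(C)C)[C@@H](c1ccc(O[Si](C)(C)C(C)(C)C)c(O[Si](C)(C)C(C)(C)C)c1)O2)[C@@H](C(=O)N1C(=O)OC[C@@H]1Cc1ccccc1)Oc1ccc(/C=C/C(=O)OC)cc1Br | intermediate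
22 | methyl (E)-3-[3-bromo-4-[(1R,2R)-1,3-dihydroxy-1-[(2R,3R)-2-[3,4-bis(tert-butyldimethylsilyloxy)phenyl]-3-[(tert-butyldimethylsilyloxy)methyl]-2,3-dihydro-1,4-benzodioxin-6-yl]propan-2-yl]oxyphenyl]prop-2-enoate | O[C@H](c1ccc2c(c1)O[C@H](CO[Si](C)(C)C(C)(C)C)[C@@H](c1ccc(O[Si](C)(C)C(C)(C)C)c(O[Si](C)(C)C(C)(C)C)c1)O2)[C@@H](CO)Oc1ccc(/C=C/C(=O)OC)cc1Br | intermediate
23 | methyl (E)-3-[3-bromo-4-[(1R,2R)-3-(tert-butyldimethylsilyloxy)-1-hydroxy-1-[(2R,3R)-2-[3,4-bis(tert-butyldimethylsilyloxy)phenyl]-3-[(tert-butyldimethylsilyloxy)methyl]-2,3-dihydro-1,4-benzodioxin-6-yl]propan-2-yl]oxyphenyl]prop-2-enoate | O[C@H](c1ccc2c(c1)O[C@H](CO[Si](C)(C)C(C)(C)C)[C@@H](c1ccc(O[Si](C)(C)C(C)(C)C)c(O[Si](C)(C)C(C)(C)C)c1)O2)[C@@H](CO[Si](C)(C)C(C)(C)C)Oc1ccc(/C=C/C(=O)OC)cc1Br | intermediate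
24 | methyl (E)-3-[(2R,3R)-3-[(2R,3R)-2-[3,4-bis(tert-butyldimethylsilyloxy)phenyl]-3-[(tert-butyldimethylsilyloxy)methyl]-2,3-dihydro-1,4-benzodioxin-6-yl]-2-[(tert-butyldimethylsilyloxy)methyl]-2,3-dihydro-1,4-benzodioxin-6-yl]prop-2-enoate | COC(=O)/C=C/c1ccc2c(c1)O[C@H](c1ccc3c(c1)O[C@H](CO[Si](C)(C)C(C)(C)C)[C@@H](c1ccc(O[Si](C)(C)C(C)(C)C)c(O[Si](C)(C)C(C)(C)C)c1)O3)[C@@H](CO[Si](C)(C)C(C)(C)C)O2 | intermediate
25 | (E)-3-[(2R,3R)-3-[(2R,3R)-2-[3,4-bis(tert-butyldimethylsilyloxy)phenyl]-3-[(tert-butyldimethylsilyloxy)methyl]-2,3-dihydro-1,4-benzodioxin-6-yl]-2-[(tert-butyldimethylsilyloxy)methyl]-2,3-dihydro-1,4-benzodioxin-6-yl]prop-2-en-1-ol | OC/C=C/c1ccc2c(c1)O[C@H](c1ccc3c(c1)O[C@H](CO[Si](C)(C)C(C)(C)C)[C@@H](c1ccc(O[Si](C)(C)C(C)(C)C)c(O[Si](C)(C)C(C)(C)C)c1)O3)[C@@H](CO[Si](C)(C)C(C)(C)C)O2 | intermediate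
26 | (E)-3-[(2R,3R)-3-[(2R,3R)-2-(3,4-dihydroxyphenyl)-3-(hydroxymethyl)-2,3-dihydro-1,4-benzodioxin-6-yl]-2-(hydroxymethyl)-2,3-dihydro-1,4-benzodioxin-6-yl]prop-2-en-1-ol | OC/C=C/c1ccc2c(c1)O[C@H](c1ccc3c(c1)O[C@H](CO)[C@@H](c1ccc(O)c(O)c1)O3)[C@@H](CO)O2 | target

## Step count and least certain steps

Total: 17 steps. Longest linear sequence: 13 steps (steps 1 to 7, then 12 to 17); the ring A fragment takes 4 steps (8 to 11) before it joins at step 12.

**Step 4 (key step).** The most likely failures are these:
- the weakly basic aryl acetal oxygens may not capture the carbene, so that carbene dimerisation or insertion into the acetal C–H bond takes over;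
- the ylide may leave the metal before the shift, or the ion pair may recombine outside the influence of the ligand, which would give poor enantioselectivity;
- the ion pair may recombine at the enolate oxygen.

Fallback by known chemistry, from 2 back to 11:
- Methyl 4-bromo-3-hydroxybenzoate F1 is alkylated with 13 (K2CO3, DMF) to methyl 4-bromo-3-(2-tert-butoxy-2-oxoethoxy)benzoate F2.
- TFA converts F2 into 2-[2-bromo-5-(methoxycarbonyl)phenoxy]acetic acid F3.
- Pivaloyl chloride and Et3N give the mixed pivalic anhydride F4, which acylates (S)-4-benzyloxazolidin-2-one (LiCl) to methyl 3-[2-[(4S)-4-benzyl-2-oxooxazolidin-3-yl]-2-oxoethoxy]-4-bromobenzoate F5.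
- Bu2BOTf and i-Pr2NEt give the dibutylboron Z-enolate F6, which adds to aldehyde 2 in an Evans syn-aldol reaction to give the (2S,3R) aldol adduct F7.
- NaBH4 in THF/H2O removes the auxiliary to give the 1,3-diol F8, and TBSCl with imidazole silylates the primary hydroxyl to the bromo alcohol F9.
- Pd(OAc)2 with 2-(di-tert-butylphosphino)-1,1'-binaphthyl and K3PO4 closes ring D at the aryl carbon para to the ester, with retention, to methyl (2R,3R)-2-[3,4-bis(tert-butyldimethylsilyloxy)phenyl]-3-[(tert-butyldimethylsilyloxy)methyl]-2,3-dihydro-1,4-benzodioxine-6-carboxylate F10.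
- DIBAL-H gives the benzylic alcohol F11, and MnO2 oxidises it to 11.

**Step 15.** The palladium alkoxide of the secondary benzylic alcohol may undergo β-hydride elimination (oxidation to the ketone with loss of bromine) faster than C–O reductive elimination, and the hot basic medium may strip aryl silyl ethers.

Fallback, from 23 back to 24, making the bond at the benzylic carbon instead:
- Miyaura borylation of 23 (B2pin2, Pd(dppf)Cl2, KOAc, dioxane) gives the pinacol boronate F12.
- NaBO3·4H2O in THF/H2O oxidises F12 to the phenol F13.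
- Catalytic PPTS in toluene ionises the para-oxygenated benzylic alcohol of F13, and the phenol traps the cation to close ring B to 24. The trans ring is then set by the adjacent aryloxy-bearing centre, with both substituents pseudo-equatorial.

**Step 3.** The ester-deactivated catechol may exchange incompletely against a strained five-membered aryl acetal, and the acid may remove silyl groups or hydrolyse the product on work-up.

Fallback, from 2 and 4 back to 5, replacing the equilibrium by an irreversible silyl transfer: 4 is converted with Me3SiCl and Et3N into methyl 3,4-bis(trimethylsilyloxy)benzoate F14, which condenses with aldehyde 2 under catalytic Me3SiOTf in CH2Cl2 at −78 °C (Noyori acetalisation) to give 5 directly, without 3.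

**Step 17.** The liberated catechol may oxidise to the quinone and polymerise if the fluoride medium becomes basic, and a more acidic fluoride source may ionise the allylic alcohol.

Fallback, from 24 back to 26, reversing the order of the last two steps: 24 is desilylated with HF·pyridine in THF/pyridine while the chain is still the robust enoate, giving the tetrahydroxy methyl enoate F15, and excess DIBAL-H in THF (−78 to 0 °C) then reduces the ester to 26.

## Further compounds

F1 | step 4 | methyl 4-bromo-3-hydroxybenzoate | COC(=O)c1ccc(Br)c(O)c1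
F2 | step 4 | methyl 4-bromo-3-(2-tert-butoxy-2-oxoethoxy)benzoate | COC(=O)c1ccc(Br)c(OCC(=O)OC(C)(C)C)c1
F3 | step 4 | 2-[2-bromo-5-(methoxycarbonyl)phenoxy]acetic acid | COC(=O)c1ccc(Br)c(OCC(=O)O)c1
F4 | step 4 | mixed anhydride of F3 with pivalic acid | COC(=O)c1ccc(Br)c(OCC(=O)OC(=O)C(C)(C)C)c1
F5 | step 4 | methyl 3-[2-[(4S)-4-benzyl-2-oxooxazolidin-3-yl]-2-oxoethoxy]-4-bromobenzoate | COC(=O)c1ccc(Br)c(OCC(=O)N2C(=O)OC[C@@H]2Cc2ccccc2)c1
F6 | step 4 | (Z)-dibutylboron enolate of F5 | CCCCB(CCCC)O/C(=C\Oc1cc(C(=O)OC)ccc1Br)N1C(=O)OC[C@@H]1Cc1ccccc1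
F7 | step 4 | methyl 3-[(1S,2R)-1-[(4S)-4-benzyl-2-oxooxazolidine-3-carbonyl]-2-[3,4-bis(tert-butyldimethylsilyloxy)phenyl]-2-hydroxyethoxy]-4-bromobenzoate, the (2S,3R) syn-aldol adduct | COC(=O)c1ccc(Br)c(c1)O[C@H](C(=O)N1C(=O)OC[C@@H]1Cc1ccccc1)[C@@H](c1ccc(O[Si](C)(C)C(C)(C)C)c(O[Si](C)(C)C(C)(C)C)c1)O
F8 | step 4 | methyl 4-bromo-3-[(1R,2R)-1-[3,4-bis(tert-butyldimethylsilyloxy)phenyl]-1,3-dihydroxypropan-2-yl]oxybenzoate | COC(=O)c1ccc(Br)c(c1)O[C@H](CO)[C@@H](c1ccc(O[Si](C)(C)C(C)(C)C)c(O[Si](C)(C)C(C)(C)C)c1)O
F9 | step 4 | methyl 4-bromo-3-[(1R,2R)-1-[3,4-bis(tert-butyldimethylsilyloxy)phenyl]-3-(tert-butyldimethylsilyloxy)-1-hydroxypropan-2-yl]oxybenzoate | COC(=O)c1ccc(Br)c(c1)O[C@H](CO[Si](C)(C)C(C)(C)C)[C@@H](c1ccc(O[Si](C)(C)C(C)(C)C)c(O[Si](C)(C)C(C)(C)C)c1)O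
F10 | step 4 | methyl (2R,3R)-2-[3,4-bis(tert-butyldimethylsilyloxy)phenyl]-3-[(tert-butyldimethylsilyloxy)methyl]-2,3-dihydro-1,4-benzodioxine-6-carboxylate | COC(=O)c1ccc2c(c1)O[C@H](CO[Si](C)(C)C(C)(C)C)[C@@H](c1ccc(O[Si](C)(C)C(C)(C)C)c(O[Si](C)(C)C(C)(C)C)c1)O2
F11 | step 4 | [(2R,3R)-2-[3,4-bis(tert-butyldimethylsilyloxy)phenyl]-3-[(tert-butyldimethylsilyloxy)methyl]-2,3-dihydro-1,4-benzodioxin-6-yl]methanol | OCc1ccc2c(c1)O[C@H](CO[Si](C)(C)C(C)(C)C)[C@@H](c1ccc(O[Si](C)(C)C(C)(C)C)c(O[Si](C)(C)C(C)(C)C)c1)O2
F12 | step 15 | pinacol boronate from 23 (bromine replaced by 4,4,5,5-tetramethyl-1,3,2-dioxaborolan-2-yl) | O[C@H](c1ccc2c(c1)O[C@H](CO[Si](C)(C)C(C)(C)C)[C@@H](c1ccc(O[Si](C)(C)C(C)(C)C)c(O[Si](C)(C)C(C)(C)C)c1)O2)[C@@H](CO[Si](C)(C)C(C)(C)C)Oc1ccc(/C=C/C(=O)OC)cc1B1OC(C)(C)C(C)(C)O1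
F13 | step 15 | phenol from 23 (bromine replaced by hydroxyl) | O[C@H](c1ccc2c(c1)O[C@H](CO[Si](C)(C)C(C)(C)C)[C@@H](c1ccc(O[Si](C)(C)C(C)(C)C)c(O[Si](C)(C)C(C)(C)C)c1)O2)[C@@H](CO[Si](C)(C)C(C)(C)C)Oc1ccc(/C=C/C(=O)OC)cc1O
F14 | step 3 | methyl 3,4-bis(trimethylsilyloxy)benzoate | COC(=O)c1ccc(O[Si](C)(C)C)c(O[Si](C)(C)C)c1
F15 | step 17 | methyl (E)-3-[(2R,3R)-3-[(2R,3R)-2-(3,4-dihydroxyphenyl)-3-(hydroxymethyl)-2,3-dihydro-1,4-benzodioxin-6-yl]-2-(hydroxymethyl)-2,3-dihydro-1,4-benzodioxin-6-yl]prop-2-enoate | COC(=O)/C=C/c1ccc2c(c1)O[C@H](c1ccc3c(c1)O[C@H](CO)[C@@H](c1ccc(O)c(O)c1)O3)[C@@H](CO)O2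
A1 | alternative 1 | bis-benzodioxane aldehyde with free ring B hydroxymethyl and benzyl-protected rings D and E | O=Cc1ccc2c(c1)O[C@H](c1ccc3c(c1)O[C@H](COCc1ccccc1)[C@@H](c1ccc(OCc4ccccc4)c(OCc4ccccc4)c1)O3)[C@@H](CO)O2
A2 | alternative 1 | 4-hydroxy-3-[(R)-aryl[(2S)-oxiran-2-yl]methoxy]benzaldehyde, the epoxide precursor of A1 | O=Cc1ccc(O)c(c1)O[C@H](c1ccc3c(c1)O[C@H](COCc1ccccc1)[C@@H](c1ccc(OCc4ccccc4)c(OCc4ccccc4)c1)O3)[C@@H]1CO1
A3 | alternative 2 | methyl (2R,3R)-3-(4-benzyloxy-3-bromophenyl)-2-(benzyloxymethyl)-2,3-dihydro-1,4-benzodioxine-6-carboxylate | COC(=O)c1ccc2c(c1)O[C@H](c1ccc(OCc3ccccc3)c(Br)c1)[C@@H](COCc1ccccc1)O2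
A4 | alternative 2 | methyl 4-[(2S)-1-benzyloxy-3-(4-benzyloxy-3-bromophenyl)propan-2-yl]oxy-3-hydroxybenzoate | COC(=O)c1ccc(O[C@H](COCc2ccccc2)Cc2ccc(OCc3ccccc3)c(Br)c2)c(O)c1
A5 | alternative 3 | dimethyl (2R,3S)-2-[3,4-bis(benzyloxy)phenyl]-2,3-dihydro-1,4-benzodioxine-3,6-dicarboxylate | COC(=O)c1ccc2c(c1)O[C@H](C(=O)OC)[C@@H](c1ccc(OCc3ccccc3)c(OCc3ccccc3)c1)O2
A6 | alternative 3 | methyl 3-[(Z)-2-[3,4-bis(benzyloxy)phenyl]-1-(methoxycarbonyl)ethenyl]oxy-4-hydroxybenzoate | COC(=O)c1ccc(O)c(c1)O/C(C(=O)OC)=C\c1ccc(OCc2ccccc2)c(OCc2ccccc2)c1
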